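**Plan** (target numbered as a cyclohepta[b]furan: O1, C2, C3, C3a, C4–C8, C8a)

1. Retrosynthesis: cut the C8 ester; then take C6 (the CH–CH3 unit) and the C7 hydroxyl out of the seven-membered carbocycle (cut C5–C6 and C6–C7, rejoin C5–C7); then cut the C7–acyl bond and the lactone C3–C3a bond, arriving at a trans-4,5-dioxygenated cyclohexenone from (−)-quinic acid.
2. Enabling feature: in C5(=O)–C6H(CH3)–C7(OH)(COR) the ring ketone and the exocyclic crotonoyl C=O are 1,4-related, so the carbocycle C3a–C4–C5–C6–C7–C8–C8a is the one-carbon homologue of a 2-acylcyclohexanone. C7 is the enolate carbon left when a carbenoid carbon is inserted between the ring C=O and the acyl-bearing carbon.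
3. Forward: quinic acid gives the six-membered carbocycle; the lactone ring is closed by a tethered vinyl-radical cyclisation from the C8a oxygen; the crotonoyl group comes from an aldol/oxidation; a zinc-carbenoid ring expansion with in-flask hydroxylation gives the seven-membered ring; desilylation and esterification finish.
4. Stereochemistry: C8a and C8 are C4 and C5 of quinic acid; C3a comes from the cis-selective radical cyclisation; C7 from oxygen transfer anti to the C8 silyloxy group; C6 by equilibration α to the ketone; the ester centre from (S)-2-methylbutanoic acid.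

Key step: step 10

Assumption: C6, α to the ring ketone, is epimerisable, and the natural configuration (methyl trans to the crotonoyl group and to the C8 oxygen, avoiding a syn-1,3 contact) is taken as the thermodynamically preferred one.

Numbering in names: compounds 4–11 as cyclohexanones (C1 = C=O, quinic acid numbering); 12–18 as 1-benzofurans (O1, C2, C3, C3a, C4–C7, C7a); 19–22 as above.

**Step 1**
Reactants: 1 (−)-quinic acid
Product: 2 3,4-O-isopropylidene-1,5-quinide
Conditions: 2,2-dimethoxypropane, TsOH·H2O (cat.), acetone, reflux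
Reagents that add atoms: 2,2-dimethoxypropane, COC(C)(C)OC
Why: Acid-catalysed acetalisation protects the cis-3,4-diol while the carboxyl lactonises onto the cis 5-hydroxyl, so the trans-4,5-diol is differentiated without touching a stereocentre.

**Step 2**
Reactants: 2 3,4-O-isopropylidene-1,5-quinide
Product: 3 1-(hydroxymethyl)-3,4-O-isopropylidenecyclohexane-1,3,4,5-tetrol (configuration as in 1)
Conditions: NaBH4, EtOH, 0 °C to rt
Reagents that add atoms: none
Why: Borohydride reduction of the strained bridged lactone should give the primary alcohol and free the 5-hydroxyl, with no stereocentre affected.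

**Step 3**
Reactants: 3 1-(hydroxymethyl)-3,4-O-isopropylidenecyclohexane-1,3,4,5-tetrol
Product: 4 (3R,4S,5R)-5-hydroxy-3,4-(isopropylidenedioxy)cyclohexan-1-one
Conditions: NaIO4, H2O (pH 7 buffer), 0 °C to rt
Reagents that add atoms: none
Why: Periodate glycol cleavage of the only free 1,2-diol (tertiary C1–OH and CH2OH) should give the C1 ketone and formaldehyde, the acetonide masking the other vicinal oxygens.

**Step 4**
Reactants: 4 (3R,4S,5R)-5-hydroxy-3,4-(isopropylidenedioxy)cyclohexan-1-one
Product: 5 (3R,4R,5R)-5-(tert-butyldimethylsilyloxy)-3,4-(isopropylidenedioxy)cyclohexan-1-one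
Conditions: TBSCl, imidazole, DMF, 0 °C to rt
Reagents that add atoms: tert-butyldimethylsilyl chloride, CC(C)(C)[Si](C)(C)Cl
Why: Standard silylation of the secondary alcohol; the silyl ether is a poor leaving group and so steers the next elimination to the acetonide oxygen.

**Step 5**
Reactants: 5 (3R,4R,5R)-5-(tert-butyldimethylsilyloxy)-3,4-(isopropylidenedioxy)cyclohexan-1-one
Product: 6 (4R,5R)-5-(tert-butyldimethylsilyloxy)-4-hydroxycyclohex-2-en-1-one
Conditions: DBU (0.2 equiv), CH2Cl2, 0 °C
Reagents that add atoms: none
Why: E1cB β-elimination, in which enolisation towards C2 expels the axial C3 acetonide oxygen and the resulting hemiketal alkoxide loses acetone, should give the γ-hydroxy enone with the C4 hydroxyl free and the equatorial C5 silyl ether retained, both stereocentres untouched.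

**Step 6**
Reactants: 6 (4R,5R)-5-(tert-butyldimethylsilyloxy)-4-hydroxycyclohex-2-en-1-one; 7 methoxyallene
Product: 8 (4R,5R)-4-[(2-bromo-1-methoxyprop-2-en-1-yl)oxy]-5-(tert-butyldimethylsilyloxy)cyclohex-2-en-1-one (both acetal epimers)
Conditions: NBS, CH2Cl2, −40 to 0 °C
Reagents that add atoms: N-bromosuccinimide, O=C1CCC(=O)N1Br
Why: Haloacetalisation of an alkoxyallene (bromonium attack on the central allene carbon, capture of the oxocarbenium ion by the C4 hydroxyl) should give the 2-bromoallyl mixed acetal, a vinyl-radical precursor of the Ueno–Stork type whose acetal centre is a mixture removed in step 9.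

**Step 7**
Reactants: 8 (4R,5R)-4-[(2-bromo-1-methoxyprop-2-en-1-yl)oxy]-5-(tert-butyldimethylsilyloxy)cyclohex-2-en-1-one; 9 (E)-but-2-enal
Product: 11 aldol adduct 6-[(2E)-1-hydroxybut-2-en-1-yl] derivative of 8, via lithium dienolate 10 (not isolated)
Conditions: LiHMDS (1.05 equiv), THF, −78 °C; then 9, −78 °C; AcOH quench
Reagents that add atoms: none
Why: Kinetic α′-deprotonation of the enone gives the cross-conjugated dienolate, whose aldol 1,2-addition to crotonaldehyde places the four-carbon acyl precursor at C6 regiospecifically, the two new centres being mixtures that become sp2 or enolisable in step 9.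

**Step 8**
Reactants: 11 aldol adduct 6-[(2E)-1-hydroxybut-2-en-1-yl] derivative of 8
Product: 12 (3aS,7R,7aR)-7-(tert-butyldimethylsilyloxy)-6-[(2E)-1-hydroxybut-2-en-1-yl]-2-methoxy-3-methylidenehexahydro-1-benzofuran-5(4H)-one (cis-fused; mixtures at C2 and C6 and at the carbinol)
Conditions: Bu3SnH (slow addition), AIBN (cat.), PhH, 80 °C
Reagents that add atoms: none
Why: Tin-hydride-mediated vinyl radical formation and 5-exo-trig cyclisation onto the enone β-carbon (Ueno–Stork-type radical cyclisation) should close the methylene-bearing oxacycle, the two-atom tether from the C4 oxygen forcing the new C–C bond onto the same face and so setting the cis ring fusion (C3a).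

**Step 9**
Reactants: 12 (3aS,7R,7aR)-7-(tert-butyldimethylsilyloxy)-6-[(2E)-1-hydroxybut-2-en-1-yl]-2-methoxy-3-methylidenehexahydro-1-benzofuran-5(4H)-one
Product: 14 (3aS,7R,7aR)-6-[(2E)-but-2-enoyl]-7-(tert-butyldimethylsilyloxy)-3-methylidenetetrahydro-1-benzofuran-2,5(3H,4H)-dione (enolised β-diketone), via keto lactol 13 (not isolated)
Conditions: Jones reagent (CrO3, aq H2SO4), acetone, 0 °C
Reagents that add atoms: water, O
Why: Jones oxidation should turn the allylic alcohol into the enone and, after acid hydrolysis of the methyl acetal to the lactol, give the α-methylene-γ-lactone, which also removes the stereo-mixtures carried from steps 6 and 7.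

**Step 10**
Reactants: 14 (3aS,7R,7aR)-6-[(2E)-but-2-enoyl]-7-(tert-butyldimethylsilyloxy)-3-methylidenetetrahydro-1-benzofuran-2,5(3H,4H)-dione; 15 1,1-diiodoethane
Product: 19 (3aS,6R,7S,8S,8aR)-7-[(2E)-but-2-enoyl]-8-(tert-butyldimethylsilyloxy)-7-hydroxy-6-methyl-3-methylidenehexahydro-2H-cyclohepta[b]furan-2,5(3H)-dione, via zinc enolate 16 (not isolated), via zinc cyclopropanolate 17 (not isolated), via ring-expanded zinc dienolate 18 (not isolated)
Conditions: Et2Zn, 15, CH2Cl2, 0 °C; add 14, 0 °C to rt; then dimethyldioxirane (acetone), −78 to −20 °C; aq NH4Cl; then DBU (cat.), CH2Cl2, 0 °C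
Reagents that add atoms: dimethyldioxirane, CC1(C)OO1
Why: Proposed new method: Et2Zn converts the enolised β-diketone into zinc enolate 16, which is C-alkylated at the acyl-bearing carbon by the carbenoid EtZnCH(CH3)I; the α-zincioethyl group then adds to the adjacent ring carbonyl to give the donor–acceptor cyclopropanolate 17, whose shared C–C bond fragments in a retro-aldol sense so that CH(CH3) is inserted between the ring C=O and the acyl-bearing carbon, and the regiodefined zinc dienolate 18 is hydroxylated at carbon by dimethyldioxirane. The closest known reaction type is the zinc-carbenoid homologation (chain extension and ring expansion) of β-keto esters and β-diketones, known with 1,1-diiodoethane and with trapping of the zinc enolate by aldehydes or iodine, and dimethyldioxirane oxidation of metal enolates is also known, but their combination on a 2-acylcyclohexanone is not. The only ring closed is the transient cyclopropane (3-exo-trig); the seven-membered ring arises by cleavage of the shared bond of the bicyclo[4.1.0] intermediate, not by a closure. The new C7 centre is controlled by the bulky silyloxy group on C8, which shields one face of the exocyclic enolate so that oxygen enters anti to it (hydroxyl trans to OSi, crotonoyl cis); the new C6 centre is α to the ring ketone and is set thermodynamically in the DBU equilibration. The step needs the zincated carbon to attack the saturated ring carbonyl and not the crotonoyl carbonyl, which conjugation makes less electrophilic, and it needs the electron-poor methylene-lactone and enone C=C bonds to stay untouched, which should hold for an electrophilic zinc carbenoid and for dimethyldioxirane at low temperature.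

**Step 11**
Reactants: 19 (3aS,6R,7S,8S,8aR)-7-[(2E)-but-2-enoyl]-8-(tert-butyldimethylsilyloxy)-7-hydroxy-6-methyl-3-methylidenehexahydro-2H-cyclohepta[b]furan-2,5(3H)-dione
Product: 20 (3aS,6R,7S,8S,8aR)-7-[(2E)-but-2-enoyl]-7,8-dihydroxy-6-methyl-3-methylidenehexahydro-2H-cyclohepta[b]furan-2,5(3H)-dione
Conditions: HF·pyridine, pyridine/THF, 0 °C to rt
Reagents that add atoms: none
Why: Fluoride-mediated Si–O cleavage under buffered acidic conditions should free the secondary C8 hydroxyl while avoiding the alkoxide that could trigger retro-aldol cleavage or oxa-Michael addition to the crotonoyl group.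

**Step 12**
Reactants: 20 (3aS,6R,7S,8S,8aR)-7-[(2E)-but-2-enoyl]-7,8-dihydroxy-6-methyl-3-methylidenehexahydro-2H-cyclohepta[b]furan-2,5(3H)-dione; 21 (S)-2-methylbutanoic acid
Product: 22 target, (3aS,6R,7S,8S,8aR)-7-[(2E)-but-2-enoyl]-7-hydroxy-6-methyl-3-methylidene-2,5-dioxooctahydro-2H-cyclohepta[b]furan-8-yl (2S)-2-methylbutanoate
Conditions: EDC·HCl, DMAP (cat.), CH2Cl2, 0 °C
Reagents that add atoms: none
Why: Carbodiimide/DMAP (Steglich) esterification should acylate the secondary C8 hydroxyl and leave the tertiary C7 hydroxyl, the mild conditions preserving the α-stereocentre of the (S)-acid, which supplies the last stereocentre.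

**Compound list**

1 | (−)-quinic acid | OC(=O)[C@]1(O)C[C@@H](O)[C@@H](O)[C@H](O)C1 | starting material
2 | 3,4-O-isopropylidene-1,5-quinide | O[C@@]12C[C@H]3OC(C)(C)O[C@H]3[C@@H](C1)OC2=O | intermediate
3 | 1-(hydroxymethyl)-3,4-O-isopropylidenecyclohexane-1,3,4,5-tetrol | OC[C@]1(O)C[C@H]2OC(C)(C)O[C@H]2[C@H](O)C1 | intermediate
4 | (3R,4S,5R)-5-hydroxy-3,4-(isopropylidenedioxy)cyclohexan-1-one | O=C1C[C@H]2OC(C)(C)O[C@H]2[C@H](O)C1 | intermediate
5 | (3R,4R,5R)-5-(tert-butyldimethylsilyloxy)-3,4-(isopropylidenedioxy)cyclohexan-1-one | O=C1C[C@H]2OC(C)(C)O[C@H]2[C@H](O[Si](C)(C)C(C)(C)C)C1 | intermediate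
6 | (4R,5R)-5-(tert-butyldimethylsilyloxy)-4-hydroxycyclohex-2-en-1-one | O=C1C=C[C@@H](O)[C@H](O[Si](C)(C)C(C)(C)C)C1 | intermediate
7 | methoxyallene | COC=C=C | starting material
8 | (4R,5R)-4-[(2-bromo-1-methoxyprop-2-en-1-yl)oxy]-5-(tert-butyldimethylsilyloxy)cyclohex-2-en-1-one | O=C1C=C[C@@H](OC(OC)C(Br)=C)[C@H](O[Si](C)(C)C(C)(C)C)C1 | intermediate
9 | (E)-but-2-enal (crotonaldehyde) | C/C=C/C=O | starting material
10 | cross-conjugated lithium dienolate of 8 (enolate C1=C6), not isolated | [Li]OC1=C[C@@H](O[Si](C)(C)C(C)(C)C)[C@H](OC(OC)C(Br)=C)C=C1 | intermediate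
11 | aldol adduct, 6-[(2E)-1-hydroxybut-2-en-1-yl] derivative of 8 | O=C1C=C[C@@H](OC(OC)C(Br)=C)[C@H](O[Si](C)(C)C(C)(C)C)C1C(O)/C=C/C | intermediate
12 | (3aS,7R,7aR)-7-(tert-butyldimethylsilyloxy)-6-[(2E)-1-hydroxybut-2-en-1-yl]-2-methoxy-3-methylidenehexahydro-1-benzofuran-5(4H)-one | O=C1C[C@H]2C(=C)C(OC)O[C@H]2[C@H](O[Si](C)(C)C(C)(C)C)C1C(O)/C=C/C | intermediate
13 | keto lactol, (3aS,7R,7aR)-6-[(2E)-but-2-enoyl]-7-(tert-butyldimethylsilyloxy)-2-hydroxy-3-methylidenehexahydro-1-benzofuran-5(4H)-one, not isolated | O=C1C[C@H]2C(=C)C(O)O[C@H]2[C@H](O[Si](C)(C)C(C)(C)C)C1C(=O)/C=C/C | intermediate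
14 | (3aS,7R,7aR)-6-[(2E)-but-2-enoyl]-7-(tert-butyldimethylsilyloxy)-3-methylidenetetrahydro-1-benzofuran-2,5(3H,4H)-dione | O=C1C[C@H]2C(=C)C(=O)O[C@H]2[C@H](O[Si](C)(C)C(C)(C)C)C1C(=O)/C=C/C | intermediate
15 | 1,1-diiodoethane | CC(I)I | starting material
16 | ethylzinc enolate of 14 (ring enolate C5=C6), not isolated | CC[Zn]OC1=C(C(=O)/C=C/C)[C@@H](O[Si](C)(C)C(C)(C)C)[C@@H]2OC(=O)C(=C)[C@@H]2C1 | intermediate
17 | zinc cyclopropanolate (bicyclo[4.1.0]heptane: cyclopropane from the former ring C=O carbon, the acyl-bearing carbon and the new CH–CH3; mixture at the new centres), not isolated | C/C=C/C(=O)C12C(C)C1(O[Zn]CC)C[C@H]1C(=C)C(=O)O[C@H]1[C@@H]2O[Si](C)(C)C(C)(C)C | intermediate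
18 | ring-expanded zinc dienolate (seven-membered ring, C7=C(OZnEt)–propenyl, C6 a mixture), not isolated | C/C=C/C(O[Zn]CC)=C1C(C)C(=O)C[C@H]2C(=C)C(=O)O[C@H]2[C@@H]1O[Si](C)(C)C(C)(C)C | intermediate
19 | (3aS,6R,7S,8S,8aR)-7-[(2E)-but-2-enoyl]-8-(tert-butyldimethylsilyloxy)-7-hydroxy-6-methyl-3-methylidenehexahydro-2H-cyclohepta[b]furan-2,5(3H)-dione | C=C1C(=O)O[C@@H]2[C@H]1CC(=O)[C@H](C)[C@@](O)(C(=O)/C=C/C)[C@H]2O[Si](C)(C)C(C)(C)C | intermediate
20 | (3aS,6R,7S,8S,8aR)-7-[(2E)-but-2-enoyl]-7,8-dihydroxy-6-methyl-3-methylidenehexahydro-2H-cyclohepta[b]furan-2,5(3H)-dione | C=C1C(=O)O[C@@H]2[C@H]1CC(=O)[C@H](C)[C@@](O)(C(=O)/C=C/C)[C@H]2O | intermediate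
21 | (S)-2-methylbutanoic acid | CC[C@H](C)C(=O)O | starting material
22 | CNP0153197.2, (3aS,6R,7S,8S,8aR)-7-[(2E)-but-2-enoyl]-7-hydroxy-6-methyl-3-methylidene-2,5-dioxooctahydro-2H-cyclohepta[b]furan-8-yl (2S)-2-methylbutanoate | C=C1C(=O)O[C@@H]2[C@H]1CC(=O)[C@H](C)[C@@](O)(C(=O)/C=C/C)[C@H]2OC(=O)[C@@H](C)CC | target

**Step count and risks**

Total step count: 12. Longest linear sequence: 12 steps (from 1).

Steps most likely to fail:

Step 10 (the proposed new method). The zincated carbon may attack the crotonoyl carbonyl, which extends the side chain instead of expanding the ring. The silyloxy group may be lost from zinc enolate 16 by E1cB elimination. Residual organozinc may consume the dioxirane, or oxygen transfer may show poor facial selectivity. The equilibrium at C6 may be unfavourable. The fallback uses known reaction types only and sets out from 14. The zinc-carbenoid homologation is run as a plain ring expansion, and zinc dienolate 18 is intercepted by enolate silylation (TMSCl, Et3N) to isolate the 2-silyloxydiene, trimethylsilyl dienol ether F1. Rubottom oxidation of F1 (mCPBA, NaHCO3, CH2Cl2, −20 °C) on the face anti to the C8 silyloxy group should give the 7-O-trimethylsilyl ether of 19, α-silyloxy ketone F2. F2 is equilibrated at C6 (DBU cat.) and doubly desilylated with HF·pyridine, which comes back to the route at 20.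

Step 7. The silyloxy group β to the lithium dienolate may be lost by E1cB elimination, followed by aromatisation. γ-Deprotonation may compete, and retro-aldol cleavage may occur on work-up. The fallback sets out from 8 and avoids a lithium enolate. Soft enolisation (MgBr2·OEt2, i-Pr2NEt, CH2Cl2) with 1-crotonoylbenzotriazole C-acylates the magnesium enolate directly to the enolised 6-crotonoyl enone F3. The same tin-hydride vinyl-radical cyclisation then gives the cis-fused diketone, methylene lactol ether F4. Jones oxidation of F4, now only the acetal-to-lactone change through 13, comes back to the route at 14.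

Step 12. Acylation of the hindered secondary alcohol may be slow, which lets the free C8 hydroxyl add in an oxa-Michael sense to the cis crotonoyl group. The tertiary alcohol may be acylated, or the activated acid may racemise. The fallback sets out from 19 and bypasses 20. Acid 21 is converted with cyanuric fluoride and pyridine into (S)-2-methylbutanoyl fluoride F5. Fluoride-catalysed acyl transfer to the silyl ether (F5, TBAT cat., THF) acylates the C8 oxygen as it is unmasked, so no free hydroxy enone accumulates and only the silylated oxygen reacts. This comes back to the route at 22.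

**Further compounds**

F1 | step 10 | trimethylsilyl dienol ether of the ring-expanded diketone (C7=C(OSiMe3)–propenyl; C3a, C8, C8a as in 14; C6 a mixture) | C/C=C/C(O[Si](C)(C)C)=C1C(C)C(=O)C[C@H]2C(=C)C(=O)O[C@H]2[C@@H]1O[Si](C)(C)C(C)(C)C
F2 | step 10 | 7-O-trimethylsilyl ether of 19 (C6 a mixture before equilibration) | C=C1C(=O)O[C@@H]2[C@H]1CC(=O)C(C)[C@@](O[Si](C)(C)C)(C(=O)/C=C/C)[C@H]2O[Si](C)(C)C(C)(C)C
F3 | step 7 | (4R,5R)-4-[(2-bromo-1-methoxyprop-2-en-1-yl)oxy]-6-[(2E)-but-2-enoyl]-5-(tert-butyldimethylsilyloxy)cyclohex-2-en-1-one (enolised) | O=C1C=C[C@@H](OC(OC)C(Br)=C)[C@H](O[Si](C)(C)C(C)(C)C)C1C(=O)/C=C/C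
F4 | step 7 | (3aS,7R,7aR)-6-[(2E)-but-2-enoyl]-7-(tert-butyldimethylsilyloxy)-2-methoxy-3-methylidenehexahydro-1-benzofuran-5(4H)-one | O=C1C[C@H]2C(=C)C(OC)O[C@H]2[C@H](O[Si](C)(C)C(C)(C)C)C1C(=O)/C=C/C
F5 | step 12 | (S)-2-methylbutanoyl fluoride | CC[C@H](C)C(F)=O
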